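**Retrosynthetic overview**
1. Target 18 is the (3R,4R)-trans 3-vanillyl-4-vanilloyl γ-butyrolactone. Both phenols are carried as benzyl ethers and the aryl ketone as a dioxolane, all removed at the end (hydrogenolysis, then dilute acid).
2. The C3–CH2Ar bond comes from alkylation of the enolate of the β-substituted lactone 11 with benzylic bromide 14, anti to the C4 substituent.
3. The plan rests on one feature: the ring segment C3–C2(=O)–O1–C5 around C4 is a cyclobutanone with one oxygen inserted, and C4 is the ring carbon opposite the carbonyl, on the mirror plane of cyclobutanone 9. An asymmetric Baeyer–Villiger oxidation inserts O1 between C2 and one enantiotopic CH2 and so creates C4.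
4. Cyclobutanone 9 comes from the aryl Grignard of bromide 2 and 3-methylidenecyclobutane-1-carbonitrile 3: ketone 6, dioxolane 7, then cleavage of the exocyclic alkene.
5. Ring order: the four-membered carbocycle is bought; the oxolan-2-one is the only ring made (step 5, by ring expansion); the dioxolane is a temporary mask.

Key step: step 5

Remark on the chemistry: the sense of induction of the chiral phosphoric acid for a 3-substituent that is a ketal carbon is assumed to be settled by one pilot run with each catalyst antipode; the antipode that gives (4R)-11 is used in step 5.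

**Route**

Step 1
Reactants: 1 4-bromo-2-methoxyphenol
Product: 2 1-(benzyloxy)-4-bromo-2-methoxybenzene
Conditions: BnBr (1.1 equiv), K2CO3, DMF, rt
Reagents that add atoms: benzyl bromide, BrCc1ccccc1
Why: Williamson ether synthesis, in which the phenoxide formed with K2CO3 displaces bromide from benzyl bromide by SN2 and nothing else in 1 is nucleophilic.

Step 2
Reactants: 2 1-(benzyloxy)-4-bromo-2-methoxybenzene; 3 3-methylidenecyclobutane-1-carbonitrile
Product: 6 [4-(benzyloxy)-3-methoxyphenyl](3-methylidenecyclobutyl)methanone, via aryl Grignard reagent 4 (not isolated), via N-magnesio ketimine 5 (not isolated)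
Conditions: Mg, I2 (cat.), THF, reflux; then 3, CuBr (2 mol %), THF, reflux; then 1 M aq. HCl, 0 °C → rt
Reagents that add atoms: water, O
Why: Grignard addition to a nitrile, in which magnesium insertion gives 4, which adds once to the nitrile carbon to give the ketimine salt 5 (the anionic imine is not electrophilic, so no second addition), and cold dilute acid hydrolyses the imine to the ketone while the brief contact should spare the exocyclic alkene.

Step 3
Reactants: 6 [4-(benzyloxy)-3-methoxyphenyl](3-methylidenecyclobutyl)methanone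
Product: 7 2-[4-(benzyloxy)-3-methoxyphenyl]-2-(3-methylidenecyclobutyl)-1,3-dioxolane
Conditions: Me3SiOCH2CH2OSiMe3 (2 equiv), Me3SiOTf (5 mol %), CH2Cl2, −78 → −20 °C; pyridine quench
Reagents that add atoms: 1,2-bis(trimethylsilyloxy)ethane, C[Si](C)(C)OCCO[Si](C)(C)C
Why: Silyl-triflate-catalysed ketalisation with the bis-silyl ether of ethylene glycol, in which formation of the Si–O–Si bond drives the otherwise unfavourable ketalisation of the conjugated, α-branched aryl ketone under aprotic low-temperature conditions that should leave the 1,1-disubstituted alkene and the benzyl ether untouched.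

Step 4
Reactants: 7 2-[4-(benzyloxy)-3-methoxyphenyl]-2-(3-methylidenecyclobutyl)-1,3-dioxolane
Product: 9 3-{2-[4-(benzyloxy)-3-methoxyphenyl]-1,3-dioxolan-2-yl}cyclobutan-1-one, via cyclobutane-1-methanol-1-ol diol 8 (not isolated)
Conditions: K2OsO4·2H2O (2 mol %), NaIO4 (4 equiv), 2,6-lutidine (2 equiv), 1,4-dioxane/H2O 3:1, rt
Reagents that add atoms: osmium tetroxide (formed and recycled in the flask from K2OsO4·2H2O by NaIO4), O=[Os](=O)(=O)=O; sodium periodate (terminal oxygen source), [Na+].[O-]I(=O)(=O)=O
Why: Lemieux–Johnson oxidation, in which OsO4 dihydroxylates the only alkene to diol 8 and periodate cleaves it in the same flask to the cyclobutanone and formaldehyde, while the lutidine buffer protects the acid-labile aryl ketal and the method avoids exposing the electron-rich arenes to ozone.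

Step 5
Reactants: 9 3-{2-[4-(benzyloxy)-3-methoxyphenyl]-1,3-dioxolan-2-yl}cyclobutan-1-one
Product: 11 (4R)-4-{2-[4-(benzyloxy)-3-methoxyphenyl]-1,3-dioxolan-2-yl}oxolan-2-one, via Criegee hydroperoxy hemiketal 10 (not isolated)
Conditions: 3,3'-di(pyren-1-yl)-5,5',6,6',7,7',8,8'-octahydro-1,1'-binaphthyl-2,2'-diyl hydrogen phosphate (10 mol %, antipode giving 4R), 30% aq. H2O2 (1.5 equiv), CHCl3, −40 °C; aq. Na2SO3 quench
Reagents that add atoms: hydrogen peroxide, OO
Why: This is the catalytic asymmetric Baeyer–Villiger oxidation of a prochiral 3-substituted cyclobutanone, a known reaction type for chiral phosphoric acids with aqueous H2O2: the acid holds the strained ketone and hydrogen peroxide in a hydrogen-bonded assembly, peroxide adds to give Criegee adduct 10, and one of the two enantiotopic ring CH2 groups migrates from carbon to oxygen with loss of water. The oxolan-2-one ring is therefore not closed end-on but arises by 1,2-shift ring expansion of the four-membered ring, which puts the C2–O1 and O1–C5 bonds in place. The only new stereocentre, C4, is fixed by which enantiotopic CH2 migrates, and that choice is made by the chiral pocket of the catalyst (reagent control, since the substrate has a mirror plane through C1 and C3). Chemoselectivity is needed against the electron-rich arenes, the benzyl ether and the masked aryl ketone; it is secured by the ring strain that makes the cyclobutanone by far the most electrophilic carbonyl and by the dioxolane, which hides the aryl ketone from peroxide and leaves C4 without an enolisable neighbour. The low temperature and the weak acidity of the catalyst should keep the aryl ketal intact.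

Step 6
Reactants: 12 4-(benzyloxy)-3-methoxybenzaldehyde
Product: 13 [4-(benzyloxy)-3-methoxyphenyl]methanol
Conditions: NaBH4, MeOH/THF, 0 °C
Reagents that add atoms: none
Why: Borohydride reduction of an aromatic aldehyde to the benzylic alcohol, with no other reducible group present.

Step 7
Reactants: 13 [4-(benzyloxy)-3-methoxyphenyl]methanol
Product: 14 1-(benzyloxy)-4-(bromomethyl)-2-methoxybenzene
Conditions: PBr3 (0.4 equiv), Et2O, 0 °C; used at once
Reagents that add atoms: phosphorus tribromide, BrP(Br)Br
Why: Conversion of an electron-rich benzylic alcohol into the bromide with PBr3 through a phosphite ester and bromide displacement, the product being used directly because such bromides are labile.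

Step 8
Reactants: 11 (4R)-4-{2-[4-(benzyloxy)-3-methoxyphenyl]-1,3-dioxolan-2-yl}oxolan-2-one; 14 1-(benzyloxy)-4-(bromomethyl)-2-methoxybenzene
Product: 16 (3R,4R)-3-[4-(benzyloxy)-3-methoxybenzyl]-4-{2-[4-(benzyloxy)-3-methoxyphenyl]-1,3-dioxolan-2-yl}oxolan-2-one, via lithium lactone enolate 15 (not isolated)
Conditions: LiN(SiMe3)2 (1.05 equiv), THF, −78 °C; then 14 (1.2 equiv), DMPU, −78 → −30 °C; aq. NH4Cl
Reagents that add atoms: none
Why: Diastereoselective alkylation of a lactone enolate, in which deprotonation at C3 gives planar enolate 15, the bulky aryl-dioxolanyl group on C4 blocks one face and the benzylic bromide enters anti to it by SN2 to set C3 as R (3,4-trans), while the ketal keeps C4 free of a second acidifying group and prevents base-induced opening of a β-acyloxy ketone.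

Step 9
Reactants: 16 (3R,4R)-3-[4-(benzyloxy)-3-methoxybenzyl]-4-{2-[4-(benzyloxy)-3-methoxyphenyl]-1,3-dioxolan-2-yl}oxolan-2-one
Product: 17 (3R,4R)-3-(4-hydroxy-3-methoxybenzyl)-4-[2-(4-hydroxy-3-methoxyphenyl)-1,3-dioxolan-2-yl]oxolan-2-one
Conditions: H2 (1 atm), 10% Pd/C, EtOAc, rt
Reagents that add atoms: none
Why: Heterogeneous catalytic hydrogenolysis of the two aryl benzyl ethers, which should cleave far more readily than the fully substituted benzylic C–O bonds of the aryl ketal, and keeping the ketone masked at this stage avoids its reduction, with neither stereocentre touched.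

Step 10
Reactants: 17 (3R,4R)-3-(4-hydroxy-3-methoxybenzyl)-4-[2-(4-hydroxy-3-methoxyphenyl)-1,3-dioxolan-2-yl]oxolan-2-one
Product: 18 (3R,4R)-4-(4-hydroxy-3-methoxybenzoyl)-3-(4-hydroxy-3-methoxybenzyl)oxolan-2-one
Conditions: 1 M aq. HCl, THF, 0 °C → rt
Reagents that add atoms: water, O
Why: Acid-catalysed ketal hydrolysis, made easy by the para-hydroxy group that stabilises the oxocarbenium ion, while the lactone survives dilute acid and the 3,4-trans arrangement is the thermodynamically preferred one, so C3 and C4 should keep their configuration.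

**Compound list**
1 | 4-bromo-2-methoxyphenol | COc1cc(Br)ccc1O | starting material
2 | 1-(benzyloxy)-4-bromo-2-methoxybenzene | COc1cc(Br)ccc1OCc1ccccc1 | intermediate
3 | 3-methylidenecyclobutane-1-carbonitrile | C=C1CC(C#N)C1 | starting material
4 | [4-(benzyloxy)-3-methoxyphenyl]magnesium bromide (formed in the flask) | COc1cc([Mg]Br)ccc1OCc1ccccc1 | intermediate
5 | N-(bromomagnesio)-1-[4-(benzyloxy)-3-methoxyphenyl]-1-(3-methylidenecyclobutyl)methanimine (formed in the flask) | C=C1CC(C1)C(=N[Mg]Br)c1ccc(OCc2ccccc2)c(OC)c1 | intermediate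
6 | [4-(benzyloxy)-3-methoxyphenyl](3-methylidenecyclobutyl)methanone | C=C1CC(C1)C(=O)c1ccc(OCc2ccccc2)c(OC)c1 | intermediate
7 | 2-[4-(benzyloxy)-3-methoxyphenyl]-2-(3-methylidenecyclobutyl)-1,3-dioxolane | C=C1CC(C1)C1(OCCO1)c1ccc(OCc2ccccc2)c(OC)c1 | intermediate
8 | 3-{2-[4-(benzyloxy)-3-methoxyphenyl]-1,3-dioxolan-2-yl}-1-(hydroxymethyl)cyclobutan-1-ol (cis/trans mixture, formed in the flask) | OCC1(O)CC(C1)C1(OCCO1)c1ccc(OCc2ccccc2)c(OC)c1 | intermediate
9 | 3-{2-[4-(benzyloxy)-3-methoxyphenyl]-1,3-dioxolan-2-yl}cyclobutan-1-one | O=C1CC(C1)C1(OCCO1)c1ccc(OCc2ccccc2)c(OC)c1 | intermediate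
10 | 3-{2-[4-(benzyloxy)-3-methoxyphenyl]-1,3-dioxolan-2-yl}-1-hydroperoxycyclobutan-1-ol (Criegee adduct, formed in the flask) | OOC1(O)CC(C1)C1(OCCO1)c1ccc(OCc2ccccc2)c(OC)c1 | intermediate
11 | (4R)-4-{2-[4-(benzyloxy)-3-methoxyphenyl]-1,3-dioxolan-2-yl}oxolan-2-one | O=C1C[C@H](CO1)C1(OCCO1)c1ccc(OCc2ccccc2)c(OC)c1 | intermediate
12 | 4-(benzyloxy)-3-methoxybenzaldehyde | COc1cc(C=O)ccc1OCc1ccccc1 | starting material
13 | [4-(benzyloxy)-3-methoxyphenyl]methanol | COc1cc(CO)ccc1OCc1ccccc1 | intermediate
14 | 1-(benzyloxy)-4-(bromomethyl)-2-methoxybenzene | COc1cc(CBr)ccc1OCc1ccccc1 | intermediate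
15 | lithium (4R)-4-{2-[4-(benzyloxy)-3-methoxyphenyl]-1,3-dioxolan-2-yl}-4,5-dihydrofuran-2-olate (formed in the flask) | [Li]OC1=C[C@H](CO1)C1(OCCO1)c1ccc(OCc2ccccc2)c(OC)c1 | intermediate
16 | (3R,4R)-3-[4-(benzyloxy)-3-methoxybenzyl]-4-{2-[4-(benzyloxy)-3-methoxyphenyl]-1,3-dioxolan-2-yl}oxolan-2-one | COc1cc(C[C@H]2C(=O)OC[C@@H]2C2(OCCO2)c2ccc(OCc3ccccc3)c(OC)c2)ccc1OCc1ccccc1 | intermediate
17 | (3R,4R)-3-(4-hydroxy-3-methoxybenzyl)-4-[2-(4-hydroxy-3-methoxyphenyl)-1,3-dioxolan-2-yl]oxolan-2-one | COc1cc(C[C@H]2C(=O)OC[C@@H]2C2(OCCO2)c2ccc(O)c(OC)c2)ccc1O | intermediate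
18 | (3R,4R)-4-(4-hydroxy-3-methoxybenzoyl)-3-(4-hydroxy-3-methoxybenzyl)oxolan-2-one | COc1cc(C[C@H]2C(=O)OC[C@@H]2C(=O)c2ccc(O)c(OC)c2)ccc1O | target

**Step count and risks**
Total step count: 10. Longest linear sequence: 8 steps (1, 2, 3, 4, 5, 8, 9, 10, from compound 1 to 18); steps 6 and 7 form the side branch to bromide 14.

Steps most likely to fail:

Step 5 (key step). The two enantiotopic CH2 groups may be poorly discriminated, because the 3-substituent is a fully substituted ketal carbon and not the aryl group for which such catalysts are best established. The acid and peroxide may also strip the dioxolane. The fallback sets out from 9 and comes back at 11. Cyclobutanone 9 is desymmetrised by enantioselective deprotonation with the chiral lithium amide LiN[CH(CH3)C6H5]2 (R,R or S,S antipode as required) in THF at −100 °C with Me3SiCl present as internal quench. This should give the silyl enol ether {[(3R)-3-{2-[4-(benzyloxy)-3-methoxyphenyl]-1,3-dioxolan-2-yl}cyclobut-1-en-1-yl]oxy}trimethylsilane F1. Ozonolysis of the enol ether double bond (O3, CH2Cl2/MeOH, pyridine, −78 °C, indicator end point) with NaBH4 work-up turns the silyloxy carbon into the carboxyl group and the CH into CH2OH, giving (3R)-3-{2-[4-(benzyloxy)-3-methoxyphenyl]-1,3-dioxolan-2-yl}-4-hydroxybutanoic acid F2. F2 lactonises to 11 on careful acidification to about pH 4.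

Step 8. C-alkylation next to the fully substituted ketal carbon may be slow, double alkylation and erosion of the trans selectivity may occur, and the labile benzylic bromide may decompose before it reacts. The fallback sets out from 11 (through enolate 15) and aldehyde 12 and comes back at 17. Aldol addition of 15 to 12 (THF, −78 °C) should give, anti to the C4 substituent, (3S,4R)-3-{[4-(benzyloxy)-3-methoxyphenyl](hydroxy)methyl}-4-{2-[4-(benzyloxy)-3-methoxyphenyl]-1,3-dioxolan-2-yl}oxolan-2-one F3 as a mixture of carbinol epimers. Acetylation (Ac2O, pyridine, DMAP cat., 0 °C) gives [4-(benzyloxy)-3-methoxyphenyl][(3S,4R)-4-{2-[4-(benzyloxy)-3-methoxyphenyl]-1,3-dioxolan-2-yl}-2-oxooxolan-3-yl]methyl acetate F4. Hydrogenolysis (H2, 10% Pd/C, EtOAc) then removes the benzylic acetoxy group and both benzyl ethers in one operation and gives 17 directly, with step 9 no longer needed.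

Step 3. Ketalisation of the electron-rich, α-branched aryl ketone may stall, and forcing protic conditions would isomerise or hydrate the strained exocyclic alkene. The fallback sets out from 6 and comes back at 9; it takes the ring ketone through the ketalisation at the alcohol level so that no alkene is present. The alkene of 6 is cleaved first (K2OsO4·2H2O cat., NaIO4, 2,6-lutidine, dioxane/H2O) to 3-[4-(benzyloxy)-3-methoxybenzoyl]cyclobutan-1-one F5. Only the strained ring ketone is then reduced (NaBH4, 0.3 equiv, MeOH/CH2Cl2, −78 °C) to [4-(benzyloxy)-3-methoxyphenyl](3-hydroxycyclobutyl)methanone F6 (cis/trans mixture, of no consequence). The aryl ketone is ketalised under azeotropic conditions (ethylene glycol, TsOH cat., benzene, Dean–Stark) to 3-{2-[4-(benzyloxy)-3-methoxyphenyl]-1,3-dioxolan-2-yl}cyclobutan-1-ol F7. Dess–Martin oxidation (NaHCO3, CH2Cl2) returns 9.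

**Further compounds**
F1 | step 5 | {[(3R)-3-{2-[4-(benzyloxy)-3-methoxyphenyl]-1,3-dioxolan-2-yl}cyclobut-1-en-1-yl]oxy}trimethylsilane | C[Si](C)(C)OC1=C[C@@H](C1)C1(OCCO1)c1ccc(OCc2ccccc2)c(OC)c1
F2 | step 5 | (3R)-3-{2-[4-(benzyloxy)-3-methoxyphenyl]-1,3-dioxolan-2-yl}-4-hydroxybutanoic acid | OC(=O)C[C@H](CO)C1(OCCO1)c1ccc(OCc2ccccc2)c(OC)c1
F3 | step 8 | (3S,4R)-3-{[4-(benzyloxy)-3-methoxyphenyl](hydroxy)methyl}-4-{2-[4-(benzyloxy)-3-methoxyphenyl]-1,3-dioxolan-2-yl}oxolan-2-one (carbinol epimers) | COc1cc(C(O)[C@H]2C(=O)OC[C@@H]2C2(OCCO2)c2ccc(OCc3ccccc3)c(OC)c2)ccc1OCc1ccccc1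
F4 | step 8 | [4-(benzyloxy)-3-methoxyphenyl][(3S,4R)-4-{2-[4-(benzyloxy)-3-methoxyphenyl]-1,3-dioxolan-2-yl}-2-oxooxolan-3-yl]methyl acetate (acetate epimers) | COc1cc(C(OC(C)=O)[C@H]2C(=O)OC[C@@H]2C2(OCCO2)c2ccc(OCc3ccccc3)c(OC)c2)ccc1OCc1ccccc1
F5 | step 3 | 3-[4-(benzyloxy)-3-methoxybenzoyl]cyclobutan-1-one | O=C1CC(C1)C(=O)c1ccc(OCc2ccccc2)c(OC)c1
F6 | step 3 | [4-(benzyloxy)-3-methoxyphenyl](3-hydroxycyclobutyl)methanone | OC1CC(C1)C(=O)c1ccc(OCc2ccccc2)c(OC)c1
F7 | step 3 | 3-{2-[4-(benzyloxy)-3-methoxyphenyl]-1,3-dioxolan-2-yl}cyclobutan-1-ol | OC1CC(C1)C1(OCCO1)c1ccc(OCc2ccccc2)c(OC)c1
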